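Numbering used (germacrane): C1 hemiketal carbon, C2–C3 its CH2CH2, C4 the methyl-bearing ether carbon, C5=C6 the enol-lactone alkene, C7=C11–C12 the butenolide, C8 the carbinol, C9 CH2, C10 the acetoxy carbon, C13 the CH2OAc.
Enabling feature: C1 is a masked ketone 1,4 to the C4 tertiary alcohol and belongs to both the ten-membered carbocycle (C1–C10) and the oxolane (C1, C2, C3, C4, O). An acyl–alkyl union C1–C2 therefore closes the carbocycle, and the oxolane then closes by itself.
Cuts: O–C1 and C1–C2 (thioester + alkylzinc), the (E)-ylidene butenolide back to a furan (C6, C7, C11, C12), C7–C8 (furyllithium + anhydride), C5–C6 (furyllithium + epoxide), C11–C13 (furyllithium + formaldehyde).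
Forward: 3,4-dibromofuran receives C13, the C5–C2 arm and the C8–C1 arm in turn. One operation then turns this monocyclic furan into carbocycle plus oxolane, and singlet oxygen with dehydration makes the butenolide last.
Stereochemistry: C4 from an enantioselective epoxidation of isoprenol, C10 from (S)-citramalic acid, C8 from a CBS reduction, C1 from reversible hemiketalisation steered by C4. The C5=C6 geometry comes from the nine-membered oxa-bridged ring (O, C1, C10, C9, C8, C7, C6, C5, C4), which should admit only a cis ring alkene.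

Key step: step 14

Remark: the antipodes of the bishydroxamic acid ligand (step 1) and of the oxazaborolidine (step 9) are taken to be those that give the drawn configurations by the usual models; any minor enantiomer of 3 becomes a diastereomer after step 8 and should be removable by chromatography.

Step 1
Reactants: 1 3-methylbut-3-en-1-ol (isoprenol)
Product: 2 (R)-2-(2-methyloxiran-2-yl)ethan-1-ol
Conditions: Hf(OtBu)4 (5 mol %), C2-symmetric cyclohexanediamine-derived bishydroxamic acid (6 mol %), cumene hydroperoxide, DMPU, MS 4 Å, toluene, 0 °C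
Reagents that add atoms: cumene hydroperoxide CC(C)(OO)c1ccccc1
Why: Hydroxyl-directed enantioselective epoxidation of a homoallylic alcohol, in which the substrate alkoxide binds to the chiral hafnium bishydroxamate and the peroxide oxygen is delivered to one face of the 1,1-disubstituted alkene, sets the future C4.

Step 2
Reactants: 2 (R)-2-(2-methyloxiran-2-yl)ethan-1-ol
Product: 3 (R)-2-(2-chloroethyl)-2-methyloxirane
Conditions: PPh3, CCl4, NaHCO3 (buffer), CH2Cl2, 40 °C
Reagents that add atoms: carbon tetrachloride ClC(Cl)(Cl)Cl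
Why: The Appel chlorination replaces the primary hydroxyl by SN2 under neutral conditions, leaves the epoxide and its quaternary centre untouched, and gives a C2 handle that is inert to the later organolithium steps.

Step 3
Reactants: 4 (S)-citramalic acid
Product: 5 (S)-2-acetoxy-2-methylsuccinic anhydride
Conditions: AcCl (neat), reflux; evaporate
Reagents that add atoms: acetyl chloride CC(=O)Cl
Why: Acetylation and cyclodehydration of an α-hydroxysuccinic acid with acetyl chloride is classical, and C10 is a non-enolisable quaternary centre from the chiral pool that cannot racemise.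

Step 4
Reactants: 6 3,4-dibromofuran
Product: 8 (4-bromofuran-3-yl)methanol, via 3-bromo-4-lithiofuran 7 (not isolated)
Conditions: n-BuLi (1.0 equiv), Et2O, −78 °C; HCHO (gas), −78 °C; H2O
Reagents that add atoms: formaldehyde C=O
Why: Mono bromine–lithium exchange of the symmetric dibromide at low temperature (no drift of the 3-furyllithium to an α-position) followed by 1,2-addition to formaldehyde installs C13.

Step 5
Reactants: 8 (4-bromofuran-3-yl)methanol
Product: 9 [(4-bromofuran-3-yl)methoxy](tert-butyl)dimethylsilane
Conditions: TBSCl, imidazole, DMF, rt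
Reagents that add atoms: tert-butyldimethylsilyl chloride CC(C)(C)[Si](C)(C)Cl
Why: Standard silylation gives an ether that survives LDA and t-BuLi, and whose bulk should hold back oxygen-to-carbon silyl migration in the lithiations.

Step 6
Reactants: 9 [(4-bromofuran-3-yl)methoxy](tert-butyl)dimethylsilane; 3 (R)-2-(2-chloroethyl)-2-methyloxirane
Product: 11 (S)-1-{3-bromo-4-[(tert-butyldimethylsilyloxy)methyl]furan-2-yl}-4-chloro-2-methylbutan-2-ol, via 2-lithiofuran 10 (not isolated)
Conditions: LDA (1.05 equiv), THF, −78 °C; then 3, BF3·OEt2, −78 °C; H2O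
Reagents that add atoms: none
Why: Bromine makes the adjacent α-proton (C6–H) the most acidic site for deprotonation by LDA, and the BF3-assisted SN2 opening of the epoxide at its CH2 terminus (C5) forms C5–C6 without touching the C4 stereocentre.

Step 7
Reactants: 11 (S)-1-{3-bromo-4-[(tert-butyldimethylsilyloxy)methyl]furan-2-yl}-4-chloro-2-methylbutan-2-ol
Product: 12 triethylsilyl ether of 11 (C4 OTES)
Conditions: TESOTf, 2,6-lutidine, CH2Cl2, −78 → 0 °C
Reagents that add atoms: triethylsilyl triflate CC[Si](CC)(CC)OS(=O)(=O)C(F)(F)F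
Why: Silyl triflate silylation of a hindered tertiary alcohol prevents acylation of the alkoxide in step 8 and hemiketal or spirolactone formation with the coming C8 ketone.

Step 8
Reactants: 12 triethylsilyl ether of 11; 5 (S)-2-acetoxy-2-methylsuccinic anhydride
Product: 15 allyl (S)-2-acetoxy-4-{2-[(S)-4-chloro-2-methyl-2-(triethylsilyloxy)butyl]-4-[(tert-butyldimethylsilyloxy)methyl]furan-3-yl}-2-methyl-4-oxobutanoate, via 3-furyllithium 13 (not isolated), via lithium carboxylate 14 (not isolated)
Conditions: t-BuLi (2.0 equiv), Et2O, −78 °C; cannulated into 5 (1.5 equiv), THF, −78 °C; then allyl bromide, DMF, −78 °C → rt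
Reagents that add atoms: allyl bromide C=CCBr
Why: After bromine–lithium exchange the flanked furyllithium should open the cyclic anhydride at the CH2-flanked carbonyl (C8) rather than at the one next to quaternary C10 (aryl ketone synthesis by anhydride opening, inverse addition against over-addition), and the carboxylate set free is O-allylated in the same flask.

Step 9
Reactants: 15 keto allyl ester
Product: 16 allyl (2S,4R)-2-acetoxy-4-hydroxy analogue of 15 (C8 OH)
Conditions: (S)-Me-CBS (20 mol %), catecholborane, toluene, −78 → −40 °C; H2O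
Reagents that add atoms: none
Why: In the Corey–Bakshi–Shibata reduction the disubstituted furyl group should act as the large and the CH2 side as the small substituent, so the (S)-oxazaborolidine delivers hydride to give (R)-C8, and catecholborane spares the allyl alkene.

Step 10
Reactants: 16 C8 alcohol
Product: 17 C8 tert-butyldimethylsilyl ether of 16
Conditions: TBSOTf (1.1 equiv), 2,6-lutidine, CH2Cl2, −78 °C, directly after step 9
Reagents that add atoms: tert-butyldimethylsilyl triflate CC(C)(C)[Si](C)(C)OS(=O)(=O)C(F)(F)F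
Why: Fast non-nucleophilic silylation caps the C8 hydroxyl before it can lactonise onto C1 or take over the C10 acetyl group.

Step 11
Reactants: 17 fully protected allyl ester
Product: 18 (2S,4R)-carboxylic acid from 17 (C1 CO2H)
Conditions: Pd(PPh3)4 (5 mol %), morpholine, THF, rt; pH 4 buffer
Reagents that add atoms: none
Why: In this Tsuji–Trost-type deallylation zerovalent palladium ionises only the allyl ester and morpholine traps the allyl unit, while acetate, silyl ethers, furan and alkyl chloride are inert.

Step 12
Reactants: 18 carboxylic acid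
Product: 19 S-ethyl thioester of 18
Conditions: EtSH, DCC, DMAP (cat.), CH2Cl2, 0 °C → rt
Reagents that add atoms: ethanethiol CCS
Why: Steglich-type thioesterification activates C1 as the only acyl group that palladium can later insert into, and is done on the chloride so that the thiol finds no reactive halide.

Step 13
Reactants: 19 chloro thioester
Product: 20 iodo thioester (C2 iodide)
Conditions: NaI (10 equiv), acetone, reflux
Reagents that add atoms: sodium iodide [Na+].[I-]
Why: The Finkelstein exchange on a neutral, fully protected molecule turns the dormant primary chloride into the iodide needed for zinc insertion.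

Step 14
Reactants: 20 iodo thioester
Product: 24 (1S,4R,8R,10S) furan-fused 1,4-epoxy hemiketal (C8 OTBS; C10 OAc; C13 OH), via alkylzinc iodide 21 (not isolated), via silylated cyclodecanone 22 (not isolated), via hydroxy ketone 23 (not isolated)
Conditions: activated Zn dust, LiCl, THF, 25–35 °C; filtered solution added by syringe pump to PdCl2(PPh3)2 (20 mol %), toluene–THF, 40 °C (final about 1 mM); concentrate; AcOH–THF–H2O 3:1:1, rt
Reagents that add atoms: none
Why: Proposed new method: zinc inserts into the primary C2–I bond, zerovalent palladium adds oxidatively to the C1–S bond of the same molecule, and transmetalation followed by reductive elimination from the acyl(alkyl)palladium joins C1 to C2. The closest known reaction type is the intermolecular Fukuyama thioester–alkylzinc ketone synthesis, whose elementary steps already serve in macrocyclic Negishi and acyl Stille closures. The ten-membered carbocycle closes through an eleven-membered palladacycle that contracts on reductive elimination (formally a 10-exo-trig acyl substitution at C1), and once acetic acid has freed the C4 hydroxyl the oxolane closes by 5-exo-trig addition to the new C1 ketone. C1 is the only new stereocentre and is set under thermodynamic control, because the reversible hemiketal can bridge the ring only with C5 and C10 cis on the oxolane, so that (R)-C4 dictates (S)-C1. The step needs cyclisation to beat oligomerisation and the thioester to be the only acyl group that reacts: slow addition of a persistent organozinc that ignores acetates without palladium, the cis disposition of both arms on the planar furan (C6, C7) and the turn-inducing quaternary centres C4 and C10 should secure this. The acid stage must distinguish the silyl ethers, and the tertiary TES and primary TBS groups are expected to leave while the flanked secondary C8 OTBS stays.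

Step 15
Reactants: 24 furan-fused hemiketal
Product: 28 8-O-TBS ether of the target, via furan endoperoxide 25 (not isolated), via hydroxybutenolide 26 (not isolated), via acetoxybutenolide 27 (not isolated)
Conditions: O2, tetraphenylporphyrin (cat.), hν (visible), CH2Cl2, −78 °C; then i-Pr2NEt, −78 °C; then Ac2O (2.3 equiv), DMAP (cat.), 0 °C → rt
Reagents that add atoms: dioxygen O=O; acetic anhydride CC(=O)OC(C)=O
Why: Singlet oxygen adds [4+2] across the furan, the base opens the endoperoxide in the Kornblum–DeLaMare manner at its only C–H bridgehead (C12), acetic anhydride acetylates the primary C13 hydroxyl and the pseudo-acid hydroxyl at C6, and loss of acetic acid toward C5 should give the alkene that is cis within the nine-membered oxa-bridged ring, which is the (E)-ylidene.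

Step 16
Reactants: 28 8-O-TBS ether of the target
Product: 29 target CNP0203479.1
Conditions: HF·pyridine, pyridine, THF, 0 °C → rt
Reagents that add atoms: none
Why: Buffered fluoride desilylation frees the C8 hydroxyl without base, so the acetates, the allylic C13 acetate, the hemiketal and all stereocentres should stay as they are.

Compound list
1 | 3-methylbut-3-en-1-ol | C=C(C)CCO | starting material
2 | (R)-2-(2-methyloxiran-2-yl)ethan-1-ol | C1[C@@](O1)(C)CCO | intermediate
3 | (R)-2-(2-chloroethyl)-2-methyloxirane | C1[C@@](O1)(C)CCCl | intermediate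
4 | (S)-citramalic acid | OC(=O)[C@@](C)(O)CC(=O)O | starting material
5 | (S)-2-acetoxy-2-methylsuccinic anhydride | O=C1[C@@](C)(OC(C)=O)CC(=O)O1 | intermediate
6 | 3,4-dibromofuran | Brc1cocc1Br | starting material
7 | 3-bromo-4-lithiofuran (not isolated) | [Li]c1cocc1Br | intermediate
8 | (4-bromofuran-3-yl)methanol | OCc1cocc1Br | intermediate
9 | [(4-bromofuran-3-yl)methoxy](tert-butyl)dimethylsilane | CC(C)(C)[Si](C)(C)OCc1cocc1Br | intermediate
10 | 2-lithio derivative of 9, lithium next to C–Br (not isolated) | CC(C)(C)[Si](C)(C)OCc1coc([Li])c1Br | intermediate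
11 | (S)-1-{3-bromo-4-[(TBSO)methyl]furan-2-yl}-4-chloro-2-methylbutan-2-ol | CC(C)(C)[Si](C)(C)OCc1coc(C[C@@](O)(C)CCCl)c1Br | intermediate
12 | C4 triethylsilyl ether of 11 | CC(C)(C)[Si](C)(C)OCc1coc(C[C@@](O[Si](CC)(CC)CC)(C)CCCl)c1Br | intermediate
13 | 3-furyllithium from 12 (not isolated) | CC(C)(C)[Si](C)(C)OCc1coc(C[C@@](O[Si](CC)(CC)CC)(C)CCCl)c1[Li] | intermediate
14 | lithium (S)-2-acetoxy-2-methyl-4-oxo-4-furylbutanoate (not isolated) | [Li+].[O-]C(=O)[C@@](C)(OC(C)=O)CC(=O)c1c(CO[Si](C)(C)C(C)(C)C)coc1C[C@@](O[Si](CC)(CC)CC)(C)CCCl | intermediate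
15 | keto allyl ester (4S,10S; C8 ketone) | C=CCOC(=O)[C@@](C)(OC(C)=O)CC(=O)c1c(CO[Si](C)(C)C(C)(C)C)coc1C[C@@](O[Si](CC)(CC)CC)(C)CCCl | intermediate
16 | C8 alcohol (4S,8R,10S) | C=CCOC(=O)[C@@](C)(OC(C)=O)C[C@@H](O)c1c(CO[Si](C)(C)C(C)(C)C)coc1C[C@@](O[Si](CC)(CC)CC)(C)CCCl | intermediate
17 | C8 OTBS allyl ester (4S,8R,10S) | C=CCOC(=O)[C@@](C)(OC(C)=O)C[C@@H](O[Si](C)(C)C(C)(C)C)c1c(CO[Si](C)(C)C(C)(C)C)coc1C[C@@](O[Si](CC)(CC)CC)(C)CCCl | intermediate
18 | C1 carboxylic acid (4S,8R,10S) | OC(=O)[C@@](C)(OC(C)=O)C[C@@H](O[Si](C)(C)C(C)(C)C)c1c(CO[Si](C)(C)C(C)(C)C)coc1C[C@@](O[Si](CC)(CC)CC)(C)CCCl | intermediate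
19 | S-ethyl thioester, C2 chloride (4S,8R,10S) | CCSC(=O)[C@@](C)(OC(C)=O)C[C@@H](O[Si](C)(C)C(C)(C)C)c1c(CO[Si](C)(C)C(C)(C)C)coc1C[C@@](O[Si](CC)(CC)CC)(C)CCCl | intermediate
20 | S-ethyl thioester, C2 iodide (4S,8R,10S) | CCSC(=O)[C@@](C)(OC(C)=O)C[C@@H](O[Si](C)(C)C(C)(C)C)c1c(CO[Si](C)(C)C(C)(C)C)coc1C[C@@](O[Si](CC)(CC)CC)(C)CCI | intermediate
21 | alkylzinc iodide from 20 (not isolated) | CCSC(=O)[C@@](C)(OC(C)=O)C[C@@H](O[Si](C)(C)C(C)(C)C)c1c(CO[Si](C)(C)C(C)(C)C)coc1C[C@@](O[Si](CC)(CC)CC)(C)CC[Zn]I | intermediate
22 | furan-fused cyclodecanone (4R,8R,10S; C4 OTES, C8 OTBS, C13 OTBS; not isolated) | O=C1CC[C@@](C)(O[Si](CC)(CC)CC)Cc2occ(CO[Si](C)(C)C(C)(C)C)c2[C@H](O[Si](C)(C)C(C)(C)C)C[C@]1(C)OC(C)=O | intermediate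
23 | C4 hydroxy C1 ketone (4R,8R,10S; C13 OH; not isolated) | O=C1CC[C@@](C)(O)Cc2occ(CO)c2[C@H](O[Si](C)(C)C(C)(C)C)C[C@]1(C)OC(C)=O | intermediate
24 | furan-fused 1,4-epoxy hemiketal (1S,4R,8R,10S) | OCc1coc(C[C@@]2(C)CC[C@](O)(O2)[C@@](C)(OC(C)=O)C[C@H]3O[Si](C)(C)C(C)(C)C)c13 | intermediate
25 | furan endoperoxide, O–O across C6 and C12 (not isolated) | OCC1=C2C3(OOC1O3)C[C@@]4(C)CC[C@](O)(O4)[C@@](C)(OC(C)=O)C[C@H]2O[Si](C)(C)C(C)(C)C | intermediate
26 | C6 hydroxybutenolide (not isolated) | OCC1=C2C(O)(OC1=O)C[C@@]3(C)CC[C@](O)(O3)[C@@](C)(OC(C)=O)C[C@H]2O[Si](C)(C)C(C)(C)C | intermediate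
27 | C6 acetoxybutenolide, C13 acetate (not isolated) | CC(=O)OCC1=C2C(OC(C)=O)(OC1=O)C[C@@]3(C)CC[C@](O)(O3)[C@@](C)(OC(C)=O)C[C@H]2O[Si](C)(C)C(C)(C)C | intermediate
28 | 8-O-TBS ether of the target (1S,4R,8R,10S; 5E) | CC(=O)OCC1=C2/C(=C\[C@@]3(C)CC[C@](O)(O3)[C@@](C)(OC(C)=O)C[C@H]2O[Si](C)(C)C(C)(C)C)OC1=O | intermediate
29 | CNP0203479.1 (1S,4R,8R,10S; 5E) | CC(=O)OCC1=C2/C(=C\[C@@]3(C)CC[C@](O)(O3)[C@@](C)(OC(C)=O)C[C@H]2O)OC1=O | target

Total steps: 16. Longest linear sequence: 13 steps (6 → 29, steps 4–16; the branch 1 → 3 joins at step 6 and is equally long).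

Steps most likely to fail

Step 14. Oligomerisation, protodezincation, or slow oxidative addition and decarbonylation at the neopentyl-type thioester may outrun ring closure. The fallback brings C1 in as an aldehyde, closes the same bond by 1,2-addition, and restores the ketone level afterwards.
- From 19, Fukuyama reduction (Et3SiH, Pd/C, acetone) should give the chloro aldehyde F1.
- Finkelstein exchange should give the iodo aldehyde F2.
- A cobalt-catalysed Nozaki–Hiyama-type alkylchromium addition (CrCl2, cobalt phthalocyanine CoC32H16N8, DMF, high dilution) should give the cyclodecanol F3 as either C1 epimer.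
- Dess–Martin oxidation converges both epimers on 22, which goes on with AcOH–THF–H2O to 24.

Step 8. The furyllithium may attack the wrong anhydride carbonyl. Silyl migration to the lithiated carbon, ring closure onto the chloride, or β-elimination of the C10 acetate from the new ketone may also compete. The fallback settles the regiochemistry on a small molecule before the union.
- From 5, aminolysis with MeNHOMe should give the Weinreb amide acid F4, which can be purified and checked.
- Allyl bromide with KHCO3 in DMF should give the allyl ester amide F5.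
- The furyllithium 13 (from 12) is then added to F5 in a Weinreb ketone synthesis, which returns to the route at 15.

Step 15. Acylation or ionisation of the free hemiketal, transannular ketal formation between the C1 hydroxyl and C6, or elimination to the wrong alkene geometry may occur. The fallback masks C1 first and dehydrates without an acylating agent.
- From 24, MeOH with PPTS should give the C1 methyl ketal F6.
- Ac2O with pyridine should give its C13 acetate F7.
- Photooxygenation followed by i-Pr2NEt should give the hydroxybutenolide F8.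
- MsCl with Et3N should give the ylidene butenolide methyl ketal F9.
- Aqueous HF in MeCN then removes the silyl group, hydrolyses the ketal, and returns to the route at 29.

Further compounds
F1 | step 14 | chloro aldehyde (C1 CHO; 4S,8R,10S) | O=C[C@@](C)(OC(C)=O)C[C@@H](O[Si](C)(C)C(C)(C)C)c1c(CO[Si](C)(C)C(C)(C)C)coc1C[C@@](O[Si](CC)(CC)CC)(C)CCCl
F2 | step 14 | iodo aldehyde (C1 CHO; 4S,8R,10S) | O=C[C@@](C)(OC(C)=O)C[C@@H](O[Si](C)(C)C(C)(C)C)c1c(CO[Si](C)(C)C(C)(C)C)coc1C[C@@](O[Si](CC)(CC)CC)(C)CCI
F3 | step 14 | furan-fused cyclodecanol (C1 OH, either epimer; 4R,8R,10S) | OC1CC[C@@](C)(O[Si](CC)(CC)CC)Cc2occ(CO[Si](C)(C)C(C)(C)C)c2[C@H](O[Si](C)(C)C(C)(C)C)C[C@]1(C)OC(C)=O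
F4 | step 8 | (S)-2-acetoxy-4-[methoxy(methyl)amino]-2-methyl-4-oxobutanoic acid | OC(=O)[C@@](C)(OC(C)=O)CC(=O)N(C)OC
F5 | step 8 | allyl (S)-2-acetoxy-4-[methoxy(methyl)amino]-2-methyl-4-oxobutanoate | C=CCOC(=O)[C@@](C)(OC(C)=O)CC(=O)N(C)OC
F6 | step 15 | C1 methyl ketal of 24 | OCc1coc(C[C@@]2(C)CC[C@](OC)(O2)[C@@](C)(OC(C)=O)C[C@H]3O[Si](C)(C)C(C)(C)C)c13
F7 | step 15 | C13 acetate of F6 | CC(=O)OCc1coc(C[C@@]2(C)CC[C@](OC)(O2)[C@@](C)(OC(C)=O)C[C@H]3O[Si](C)(C)C(C)(C)C)c13
F8 | step 15 | C6 hydroxybutenolide methyl ketal | CC(=O)OCC1=C2C(O)(OC1=O)C[C@@]3(C)CC[C@](OC)(O3)[C@@](C)(OC(C)=O)C[C@H]2O[Si](C)(C)C(C)(C)C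
F9 | step 15 | (E)-ylidene butenolide methyl ketal (8-O-TBS) | CC(=O)OCC1=C2/C(=C\[C@@]3(C)CC[C@](OC)(O3)[C@@](C)(OC(C)=O)C[C@H]2O[Si](C)(C)C(C)(C)C)OC1=O
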